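The plan rests on reading lactone C4, C3, the exocyclic carbon C1′, C2′, C3′ and lactone C5 as a cyclohexa-1,4-diene: C4 and C2′ are cis on the C3=C1′ alkene, and C5 and C3′ both carry oxygen, so they can be the two ends of a cleaved ring alkene. One catalytic asymmetric Diels–Alder reaction between an (E)-1-silyloxybutadiene and a two-point-binding propiolic imide forms C3–C4 and C1′–C2′, the C4 stereocentre and the E-alkene geometry at once. Ozonolysis with unsymmetrical work-up then frees the C3′ and C5 aldehydes one after the other for two alkenyl additions (nerol-derived alkenyl iodide, then 2-methylpropenyl bromide), lactonisation and acetylation.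

Key step: step 3

Remarks
- Locants follow the target: lactone O1, C2 (carbonyl), C3, C4, C5; side chain C1′ (exocyclic alkene carbon) to C10′ (benzoate-bearing carbon).
- A simple propiolate ester can bind a copper bis(oxazoline) centre through one oxygen only, which gives no basis for face selection. The propiolic unit is therefore used as its N-acyl oxazolidinone 7 (two-point binding); the oxazolidinone later leaves in the lactonisation, so no step is needed to remove it.
- The C4 centre is S in the target and 6R in adduct 8; the spatial arrangement is the same, only the ranking of its two carbon neighbours changes on ring cleavage.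
- Assumption: the sense of induction of the chiral ligands in step 10 and in the fallback to step 12 is assigned from models, and in step 3 whichever ligand enantiomer delivers the drawn adduct is taken; both antipodes of each ligand are available, and the sense would be confirmed on the first run.

Step 1
Reactants: 1 (E)-but-2-enal (crotonaldehyde)
Product: 2 (E)-1-(tert-butyldimethylsilyloxy)buta-1,3-diene
Conditions: TBSOTf, Et3N, Et2O, 0 °C → rt
Reagents that add atoms: tert-butyldimethylsilyl triflate, CC(C)(C)[Si](C)(C)OS(=O)(=O)C(F)(F)F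
Why: Silyl dienol ether formation: O-silylation of the enal gives a silyloxocarbenium ion from which Et3N removes a γ-proton, and the E enol ether, the only isomer that can reach the s-cis conformation needed in step 3, is expected to predominate.

Step 2
Reactants: 3 prop-2-ynoic acid; 4 1,3-oxazolidin-2-one
Product: 7 3-(prop-2-ynoyl)-1,3-oxazolidin-2-one, via mixed pivalic anhydride 5 (not isolated), via lithium oxazolidinonide 6 (not isolated)
Conditions: 3, PivCl, Et3N, THF, −78 → −20 °C; 4, n-BuLi, THF, −78 °C; combine, −78 → 0 °C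
Reagents that add atoms: none
Why: N-Acylation of a lithiated oxazolidinone by a mixed anhydride, the standard route to unsaturated N-acyl oxazolidinones, in which attack at the unhindered propioloyl carbonyl at low temperature should outrun conjugate addition.

Step 3
Reactants: 2 (E)-1-(tert-butyldimethylsilyloxy)buta-1,3-diene; 7 3-(prop-2-ynoyl)-1,3-oxazolidin-2-one
Product: 8 3-{[(6R)-6-(tert-butyldimethylsilyloxy)cyclohexa-1,4-dien-1-yl]carbonyl}-1,3-oxazolidin-2-one
Conditions: Cu(OTf)2 (10 mol%), tBu-box [2,2′-(propane-2,2-diyl)bis(4-tert-butyl-4,5-dihydro-1,3-oxazole)] (11 mol%, one enantiomer, chosen for the 6R adduct), 4 Å MS, CH2Cl2, −78 → −40 °C; cold filtration through silica, solution used at once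
Reagents that add atoms: none
Why: Proposed new method: two-point chelation of the imide carbonyls of 7 to the divalent copper centre lowers the alkyne LUMO, and the electron-rich diene 2 then adds in a concerted but asynchronous [4+2] cycloaddition (at the stepwise limit a Mukaiyama–Michael addition followed by ring closure onto the silyloxycarbenium ion, which gives the same adduct). The closest known reactions are the uncatalysed Diels–Alder additions of 1-silyloxy- and 1-acyloxybutadienes to propiolates and the copper bis(oxazoline)-catalysed additions of 1-acetoxybutadiene to acryloyl imides. The six-membered carbocycle is closed by an intermolecular suprafacial [4+2] closure in which the C3–C4 and C1′–C2′ bonds form on one face of each partner. The only new stereocentre (C6 of 8, the future C4) is controlled by the tert-butyl groups of the ligand, which screen one face of the chelated alkyne while the diene lies on the other with its silyloxy terminus over the acyl carbon; on this model one enantiomer of the ligand should give 6R, and both are equally available. The step needs ortho regioselectivity, which the donor oxygen secures by placing the largest HOMO coefficient on the unsubstituted diene terminus that bonds to the alkyne β-carbon, and it needs the E geometry of the later exocyclic alkene, which the ring enforces because C4 and C2′ are held cis on the acyl-bearing alkene.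

Step 4
Reactants: 8 3-{[(6R)-6-(tert-butyldimethylsilyloxy)cyclohexa-1,4-dien-1-yl]carbonyl}-1,3-oxazolidin-2-one
Product: 11 3-[(2E,3S)-3-(tert-butyldimethylsilyloxy)-4,4-dimethoxy-2-(3-oxopropylidene)butanoyl]-1,3-oxazolidin-2-one, via methoxy hydroperoxide aldehyde 9 (not isolated), via methoxy hydroperoxide acetal 10 (not isolated)
Conditions: O3, CH2Cl2/MeOH (5:1), Sudan Red 7B end point, −78 °C; TsOH·H2O (5 mol%), −78 → 20 °C, 1 h; NaHCO3; Me2S, rt
Reagents that add atoms: ozone, [O-][O+]=O; methanol, CO
Why: Unsymmetrical ozonolysis (Criegee mechanism): the electron-rich cis-disubstituted ring alkene reacts with ozone far faster than the acyl-conjugated one (dye end point), the primary ozonide is expected to fragment so that the carbonyl oxide forms at the carbon remote from the electron-withdrawing silyloxy group (future C3′) and is trapped by methanol, acid then acetalises the free C5 aldehyde, and Me2S finally reduces the methoxy hydroperoxide to the C3′ aldehyde, all without touching the C4 stereocentre.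

Step 5
Reactants: 12 neryl acetate [(2Z)-3,7-dimethylocta-2,6-dien-1-yl acetate]
Product: 14 (2Z)-3-methyl-6-oxohex-2-en-1-yl acetate, via secondary ozonide 13 (not isolated)
Conditions: O3 (1.0 equiv), CH2Cl2, −78 °C; Me2S, −78 °C → rt
Reagents that add atoms: ozone, [O-][O+]=O
Why: Chemoselective Criegee ozonolysis: the 6,7-alkene is the more electron-rich one because the 2,3-alkene is deactivated by the allylic acetate, so one equivalent of ozone at low temperature should cleave it alone and leave the Z alkene untouched.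

Step 6
Reactants: 14 (2Z)-3-methyl-6-oxohex-2-en-1-yl acetate
Product: 16 (2Z)-3-methylhept-2-en-6-yn-1-ol, via enyne acetate 15 (not isolated)
Conditions: dimethyl (1-diazo-2-oxopropyl)phosphonate, K2CO3, MeOH, 0 °C → rt
Reagents that add atoms: dimethyl (1-diazo-2-oxopropyl)phosphonate, CC(=O)C(=[N+]=[N-])P(=O)(OC)OC
Why: Seyferth–Gilbert homologation in its Ohira–Bestmann form turns the aldehyde into the terminal alkyne, and the same methanolic carbonate removes the acetate, which is wanted because the next two steps use butyllithium and a zirconium hydride that an ester would not survive.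

Step 7
Reactants: 16 (2Z)-3-methylhept-2-en-6-yn-1-ol
Product: 18 (2Z)-3-methyloct-2-en-6-yn-1-ol, via dilithium alkoxide acetylide 17 (not isolated)
Conditions: n-BuLi (2.1 equiv), THF, −78 → 0 °C; MeI (1.05 equiv), −78 °C → rt
Reagents that add atoms: iodomethane, CI
Why: Alkylation of a lithium acetylide: in the dianion the acetylide carbon is far more nucleophilic towards MeI than the lithium alkoxide in THF, so C-methylation should be selective.

Step 8
Reactants: 18 (2Z)-3-methyloct-2-en-6-yn-1-ol
Product: 20 (2Z,6E)-7-iodo-3-methylocta-2,6-dien-1-ol, via alkenylzirconocene 19 (not isolated)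
Conditions: Cp2Zr(H)Cl (3 equiv), THF, 50 °C; I2, 0 °C
Reagents that add atoms: iodine, [I][I]
Why: Hydrozirconation–iodination: syn addition of Zr–H, equilibrated by excess reagent and warming to the isomer with zirconium on the less hindered methyl-bearing carbon, followed by iodinolysis with retention, should give the E iodide with iodine on C7.

Step 9
Reactants: 20 (2Z,6E)-7-iodo-3-methylocta-2,6-dien-1-ol
Product: 21 (2Z,6E)-7-iodo-3-methylocta-2,6-dien-1-yl benzoate
Conditions: BzCl, pyridine, DMAP (cat.), CH2Cl2, 0 °C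
Reagents that add atoms: benzoyl chloride, O=C(Cl)c1ccccc1
Why: Routine acylation of a primary allylic alcohol installs the benzoate of the target before the fragment union, since the later chromium-mediated steps tolerate esters.

Step 10
Reactants: 11 3-[(2E,3S)-3-(tert-butyldimethylsilyloxy)-4,4-dimethoxy-2-(3-oxopropylidene)butanoyl]-1,3-oxazolidin-2-one; 21 (2Z,6E)-7-iodo-3-methylocta-2,6-dien-1-yl benzoate
Product: 22 (2Z,6E,8R,10E,12S)-12-(tert-butyldimethylsilyloxy)-8-hydroxy-13,13-dimethoxy-3,7-dimethyl-11-(2-oxo-1,3-oxazolidine-3-carbonyl)trideca-2,6,10-trien-1-yl benzoate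
Conditions: CrCl2 (10 mol%), N-[2-(4-isopropyl-4,5-dihydro-1,3-oxazol-2-yl)-6-methoxyphenyl]methanesulfonamide (single enantiomer, 11 mol%), 1,8-bis(dimethylamino)naphthalene (11 mol%), NiCl2·(2,9-dimethyl-1,10-phenanthroline) (2 mol%), Mn, Cp2ZrCl2, LiCl, MeCN, rt
Reagents that add atoms: none
Why: Catalytic asymmetric Nozaki–Hiyama–Kishi coupling: nickel activates the C–I bond with retention of alkene geometry, the alkenyl group passes to chromium and adds to the aldehyde inside the chiral ligand sphere (ligand antipode chosen for Si-face delivery, which sets C3′ as R by catalyst control), while imide, benzoate, acetal and silyl ether are inert to the organochromium reagent.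

Step 11
Reactants: 22 (2Z,6E,8R,10E,12S)-12-(tert-butyldimethylsilyloxy)-8-hydroxy-13,13-dimethoxy-3,7-dimethyl-11-(2-oxo-1,3-oxazolidine-3-carbonyl)trideca-2,6,10-trien-1-yl benzoate
Product: 24 (2Z,6E,8R,10E,12S)-12-(tert-butyldimethylsilyloxy)-3,7-dimethyl-13-oxo-11-(2-oxo-1,3-oxazolidine-3-carbonyl)-8-(triethylsilyloxy)trideca-2,6,10-trien-1-yl benzoate, via collidinium salt 23 (not isolated)
Conditions: TESOTf (3 equiv), 2,4,6-collidine (4 equiv), CH2Cl2, 0 °C; then H2O
Reagents that add atoms: triethylsilyl triflate, CC[Si](CC)(CC)OS(=O)(=O)C(F)(F)F; water, O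
Why: Non-acidic acetal cleavage: the silyl triflate ionises the dimethyl acetal, collidine traps the oxocarbenium ion as a pyridinium salt that water hydrolyses to the aldehyde, conditions that spare the TBS ether and should not epimerise C4, while the free C3′ hydroxyl is capped as its TES ether in the same flask.

Step 12
Reactants: 24 (2Z,6E,8R,10E,12S)-12-(tert-butyldimethylsilyloxy)-3,7-dimethyl-13-oxo-11-(2-oxo-1,3-oxazolidine-3-carbonyl)-8-(triethylsilyloxy)trideca-2,6,10-trien-1-yl benzoate; 25 1-bromo-2-methylprop-1-ene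
Product: 27 (2Z,6E,8R)-10-[(3E,4S,5R)-4-(tert-butyldimethylsilyloxy)-5-(2-methylprop-1-en-1-yl)-2-oxooxolan-3-ylidene]-3,7-dimethyl-8-(triethylsilyloxy)deca-2,6-dien-1-yl benzoate, via hydroxy imide 26 (not isolated)
Conditions: CrCl2, NiCl2 (cat.), DMF, rt; aqueous work-up; Et3N, DMAP (cat.), CH2Cl2, rt
Reagents that add atoms: none
Why: Nozaki–Hiyama–Kishi alkenylation under Felkin–Anh control: the bulky, non-chelating silyloxy group at C4 lies anti to the incoming alkenylchromium reagent, which should set C5 as R (4,5-anti), and the new hydroxyl then closes the trans lactone by acyl transfer from the imide with loss of oxazolidinone.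

Step 13
Reactants: 27 (2Z,6E,8R)-10-[(3E,4S,5R)-4-(tert-butyldimethylsilyloxy)-5-(2-methylprop-1-en-1-yl)-2-oxooxolan-3-ylidene]-3,7-dimethyl-8-(triethylsilyloxy)deca-2,6-dien-1-yl benzoate
Product: 28 (2Z,6E,8R)-8-hydroxy-10-[(3E,4S,5R)-4-hydroxy-5-(2-methylprop-1-en-1-yl)-2-oxooxolan-3-ylidene]-3,7-dimethyldeca-2,6-dien-1-yl benzoate
Conditions: HF·pyridine, pyridine, THF, 0 °C → rt
Reagents that add atoms: none
Why: Fluoride-mediated desilylation under buffered conditions should remove the TES and TBS groups without touching the lactone, the benzoate or the allylic alcohol.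

Step 14
Reactants: 28 (2Z,6E,8R)-8-hydroxy-10-[(3E,4S,5R)-4-hydroxy-5-(2-methylprop-1-en-1-yl)-2-oxooxolan-3-ylidene]-3,7-dimethyldeca-2,6-dien-1-yl benzoate
Product: 29 (2Z,6E,8R)-8-acetoxy-10-[(3E,4S,5R)-4-acetoxy-5-(2-methylprop-1-en-1-yl)-2-oxooxolan-3-ylidene]-3,7-dimethyldeca-2,6-dien-1-yl benzoate (CNP0262857.1)
Conditions: Ac2O, pyridine, DMAP (cat.), CH2Cl2, 0 °C → rt
Reagents that add atoms: acetic anhydride, CC(=O)OC(C)=O
Why: Standard DMAP-catalysed acetylation of both secondary hydroxyl groups should give the target without affecting any stereocentre.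

Compound list
1 | (E)-but-2-enal (crotonaldehyde) | C/C=C/C=O | starting material
2 | (E)-1-(tert-butyldimethylsilyloxy)buta-1,3-diene | C=C/C=C/O[Si](C)(C)C(C)(C)C | intermediate
3 | prop-2-ynoic acid (propiolic acid) | C#CC(=O)O | starting material
4 | 1,3-oxazolidin-2-one | O=C1NCCO1 | starting material
5 | 2,2-dimethylpropanoic prop-2-ynoic anhydride | C#CC(=O)OC(=O)C(C)(C)C | intermediate
6 | lithium 2-oxo-1,3-oxazolidin-3-ide | [Li+].O=C1[N-]CCO1 | intermediate
7 | 3-(prop-2-ynoyl)-1,3-oxazolidin-2-one | C#CC(=O)N1CCOC1=O | intermediate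
8 | 3-{[(6R)-6-(tert-butyldimethylsilyloxy)cyclohexa-1,4-dien-1-yl]carbonyl}-1,3-oxazolidin-2-one | O=C(C1=CCC=C[C@H]1O[Si](C)(C)C(C)(C)C)N1CCOC1=O | intermediate
9 | 3-[(2E,3S)-3-(tert-butyldimethylsilyloxy)-2-(3-hydroperoxy-3-methoxypropylidene)-4-oxobutanoyl]-1,3-oxazolidin-2-one (both epimers at the hydroperoxy carbon) | O=C[C@@H](O[Si](C)(C)C(C)(C)C)/C(=C\CC(OC)OO)C(=O)N1CCOC1=O | intermediate
10 | 3-[(2E,3S)-3-(tert-butyldimethylsilyloxy)-2-(3-hydroperoxy-3-methoxypropylidene)-4,4-dimethoxybutanoyl]-1,3-oxazolidin-2-one (both epimers at the hydroperoxy carbon) | COC(OC)[C@@H](O[Si](C)(C)C(C)(C)C)/C(=C\CC(OC)OO)C(=O)N1CCOC1=O | intermediate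
11 | 3-[(2E,3S)-3-(tert-butyldimethylsilyloxy)-4,4-dimethoxy-2-(3-oxopropylidene)butanoyl]-1,3-oxazolidin-2-one | COC(OC)[C@@H](O[Si](C)(C)C(C)(C)C)/C(=C\CC=O)C(=O)N1CCOC1=O | intermediate
12 | neryl acetate, (2Z)-3,7-dimethylocta-2,6-dien-1-yl acetate | CC(C)=CCC/C(C)=C\COC(C)=O | starting material
13 | (2Z)-5-(5,5-dimethyl-1,2,4-trioxolan-3-yl)-3-methylpent-2-en-1-yl acetate | CC1(C)OC(CC/C(C)=C\COC(C)=O)OO1 | intermediate
14 | (2Z)-3-methyl-6-oxohex-2-en-1-yl acetate | O=CCC/C(C)=C\COC(C)=O | intermediate
15 | (2Z)-3-methylhept-2-en-6-yn-1-yl acetate | C#CCC/C(C)=C\COC(C)=O | intermediate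
16 | (2Z)-3-methylhept-2-en-6-yn-1-ol | C#CCC/C(C)=C\CO | intermediate
17 | dilithium (2Z)-3-methylhept-2-en-6-yn-7-id-1-olate | [Li+].[Li+].[C-]#CCC/C(C)=C\C[O-] | intermediate
18 | (2Z)-3-methyloct-2-en-6-yn-1-ol | CC#CCC/C(C)=C\CO | intermediate
19 | (2Z,6E)-alkenylzirconocene chloride of 18 with zirconium on C7 and the oxygen bound as zirconocene chloride alkoxide | C/C(=C\CC/C(C)=C\CO[Zr](Cl)(C1C=CC=C1)C1C=CC=C1)[Zr](Cl)(C1C=CC=C1)C1C=CC=C1 | intermediate
20 | (2Z,6E)-7-iodo-3-methylocta-2,6-dien-1-ol | I/C(C)=C/CC/C(C)=C\CO | intermediate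
21 | (2Z,6E)-7-iodo-3-methylocta-2,6-dien-1-yl benzoate | I/C(C)=C/CC/C(C)=C\COC(=O)c1ccccc1 | intermediate
22 | (2Z,6E,8R,10E,12S)-12-(tert-butyldimethylsilyloxy)-8-hydroxy-13,13-dimethoxy-3,7-dimethyl-11-(2-oxo-1,3-oxazolidine-3-carbonyl)trideca-2,6,10-trien-1-yl benzoate | COC(OC)[C@@H](O[Si](C)(C)C(C)(C)C)/C(=C\C[C@@H](O)/C(C)=C/CC/C(C)=C\COC(=O)c1ccccc1)C(=O)N1CCOC1=O | intermediate
23 | collidinium salt of 22: C13 carries OMe and N-bound 2,4,6-trimethylpyridinium, the C8 oxygen is a TES ether, triflate counter-ion | COC([n+]1c(C)cc(C)cc1C)[C@@H](O[Si](C)(C)C(C)(C)C)/C(=C\C[C@@H](O[Si](CC)(CC)CC)/C(C)=C/CC/C(C)=C\COC(=O)c1ccccc1)C(=O)N1CCOC1=O.[O-]S(=O)(=O)C(F)(F)F | intermediate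
24 | (2Z,6E,8R,10E,12S)-12-(tert-butyldimethylsilyloxy)-3,7-dimethyl-13-oxo-11-(2-oxo-1,3-oxazolidine-3-carbonyl)-8-(triethylsilyloxy)trideca-2,6,10-trien-1-yl benzoate | O=C[C@@H](O[Si](C)(C)C(C)(C)C)/C(=C\C[C@@H](O[Si](CC)(CC)CC)/C(C)=C/CC/C(C)=C\COC(=O)c1ccccc1)C(=O)N1CCOC1=O | intermediate
25 | 1-bromo-2-methylprop-1-ene | CC(C)=CBr | starting material
26 | (2Z,6E,8R,10E,12S,13R)-12-(tert-butyldimethylsilyloxy)-13-hydroxy-3,7,15-trimethyl-11-(2-oxo-1,3-oxazolidine-3-carbonyl)-8-(triethylsilyloxy)hexadeca-2,6,10,14-tetraen-1-yl benzoate | CC(C)=C[C@@H](O)[C@@H](O[Si](C)(C)C(C)(C)C)/C(=C\C[C@@H](O[Si](CC)(CC)CC)/C(C)=C/CC/C(C)=C\COC(=O)c1ccccc1)C(=O)N1CCOC1=O | intermediate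
27 | (2Z,6E,8R)-10-[(3E,4S,5R)-4-(tert-butyldimethylsilyloxy)-5-(2-methylprop-1-en-1-yl)-2-oxooxolan-3-ylidene]-3,7-dimethyl-8-(triethylsilyloxy)deca-2,6-dien-1-yl benzoate | CC[Si](CC)(CC)O[C@H](C/C=C1/C(=O)O[C@H](C=C(C)C)[C@H]1O[Si](C)(C)C(C)(C)C)/C(C)=C/CC/C(C)=C\COC(=O)c1ccccc1 | intermediate
28 | (2Z,6E,8R)-8-hydroxy-10-[(3E,4S,5R)-4-hydroxy-5-(2-methylprop-1-en-1-yl)-2-oxooxolan-3-ylidene]-3,7-dimethyldeca-2,6-dien-1-yl benzoate | O[C@H](C/C=C1/C(=O)O[C@H](C=C(C)C)[C@H]1O)/C(C)=C/CC/C(C)=C\COC(=O)c1ccccc1 | intermediate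
29 | (2Z,6E,8R)-8-acetoxy-10-[(3E,4S,5R)-4-acetoxy-5-(2-methylprop-1-en-1-yl)-2-oxooxolan-3-ylidene]-3,7-dimethyldeca-2,6-dien-1-yl benzoate | CC(=O)O[C@H](C/C=C1/C(=O)O[C@H](C=C(C)C)[C@H]1OC(C)=O)/C(C)=C/CC/C(C)=C\COC(=O)c1ccccc1 | target

Total step count: 14.
Longest linear sequence: 10 steps (steps 5 to 14, from neryl acetate 12 to 29).

Steps most likely to fail

Step 3 (proposed new method). Face selection may be weak, because the reacting alkyne carbons lie far from the ligand and two diene orientations of similar energy lead to opposite enantiomers. Silyl transfer to the imide, or loss of silanol with aromatisation of the adduct, may also compete. The fallback uses known chemistry and sets out from 7. An uncatalysed thermal cycloaddition with commercial (E)-buta-1,3-dien-1-yl acetate (toluene, 50 °C) should give racemic 3-[(6-acetoxycyclohexa-1,4-dien-1-yl)carbonyl]-1,3-oxazolidin-2-one F1. Lipase-catalysed alcoholysis (immobilised Candida antarctica lipase B, n-BuOH, tert-butyl methyl ether, rt) follows; the empirical size rule for secondary alcohols predicts the R acetate to react. This should release 3-{[(6R)-6-hydroxycyclohexa-1,4-dien-1-yl]carbonyl}-1,3-oxazolidin-2-one F2 and leave the S acetate behind. Silylation of F2 (TBSOTf, 2,6-lutidine, CH2Cl2, −78 °C) comes back to the route at 8.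

Step 4. The primary ozonide may fragment in the other direction, or the hindered α-silyloxy aldehyde may be acetalised only in part, so that the two chain ends are not told apart; the acid may also strip the TBS group. The fallback sets out from 8 and reverses the order of the two alkenyl additions.
- Ozonolysis as in step 4 up to 9, then direct reduction with Me2S without acid, should give the dialdehyde 3-[(2E,3S)-3-(tert-butyldimethylsilyloxy)-4-oxo-2-(3-oxopropylidene)butanoyl]-1,3-oxazolidin-2-one F3.
- The unhindered C3′ aldehyde, whose oxocarbenium ion is not destabilised by an α-oxygen, should be acetalised selectively (CH(OMe)3, MeOH, PPTS, 0 °C) to 3-[(2E,3S)-3-(tert-butyldimethylsilyloxy)-2-(3,3-dimethoxypropylidene)-4-oxobutanoyl]-1,3-oxazolidin-2-one F4.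
- Alkenylation of the free C5 aldehyde with 25 under the conditions of step 12 should give the hydroxy imide 3-[(2E,3S,4R)-3-(tert-butyldimethylsilyloxy)-2-(3,3-dimethoxypropylidene)-4-hydroxy-6-methylhept-5-enoyl]-1,3-oxazolidin-2-one F5, which closes to the lactone (3E,4S,5R)-4-(tert-butyldimethylsilyloxy)-3-(3,3-dimethoxypropylidene)-5-(2-methylprop-1-en-1-yl)oxolan-2-one F6.
- Mild hydrolysis (PPTS, acetone/H2O, rt) should free 3-[(3E,4S,5R)-4-(tert-butyldimethylsilyloxy)-5-(2-methylprop-1-en-1-yl)-2-oxooxolan-3-ylidene]propanal F7.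
- Asymmetric coupling with 21 under the conditions of step 10 should give (2Z,6E,8R)-10-[(3E,4S,5R)-4-(tert-butyldimethylsilyloxy)-5-(2-methylprop-1-en-1-yl)-2-oxooxolan-3-ylidene]-8-hydroxy-3,7-dimethyldeca-2,6-dien-1-yl benzoate F8.
- HF·pyridine as in step 13 comes back to the route at 28.

Step 12. Facial selectivity may be poor, because steric control by the bulky C3 branch competes with the polar Felkin–Anh preference, and the α-silyloxy aldehyde may epimerise at C4 before it reacts. The fallback moves stereocontrol from the substrate to a chiral catalyst and sets out from 24 and 25. Bromide 25 is converted by copper-catalysed halogen exchange (CuI, NaI, N,N′-dimethylethylenediamine, dioxane, 110 °C) into 1-iodo-2-methylprop-1-ene F9. F9 is coupled with 24 under the catalytic asymmetric conditions of step 10, with the ligand antipode that delivers the alkenyl group to the Re face of the C5 aldehyde (matched with the Felkin sense). This gives 26, and lactonisation as in step 12 comes back to the route at 27.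

Further compounds
F1 | step 3 | racemic 3-[(6-acetoxycyclohexa-1,4-dien-1-yl)carbonyl]-1,3-oxazolidin-2-one | CC(=O)OC1C=CCC=C1C(=O)N1CCOC1=O
F2 | step 3 | 3-{[(6R)-6-hydroxycyclohexa-1,4-dien-1-yl]carbonyl}-1,3-oxazolidin-2-one | O=C(C1=CCC=C[C@H]1O)N1CCOC1=O
F3 | step 4 | 3-[(2E,3S)-3-(tert-butyldimethylsilyloxy)-4-oxo-2-(3-oxopropylidene)butanoyl]-1,3-oxazolidin-2-one | O=C[C@@H](O[Si](C)(C)C(C)(C)C)/C(=C\CC=O)C(=O)N1CCOC1=O
F4 | step 4 | 3-[(2E,3S)-3-(tert-butyldimethylsilyloxy)-2-(3,3-dimethoxypropylidene)-4-oxobutanoyl]-1,3-oxazolidin-2-one | O=C[C@@H](O[Si](C)(C)C(C)(C)C)/C(=C\CC(OC)OC)C(=O)N1CCOC1=O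
F5 | step 4 | 3-[(2E,3S,4R)-3-(tert-butyldimethylsilyloxy)-2-(3,3-dimethoxypropylidene)-4-hydroxy-6-methylhept-5-enoyl]-1,3-oxazolidin-2-one | CC(C)=C[C@@H](O)[C@@H](O[Si](C)(C)C(C)(C)C)/C(=C\CC(OC)OC)C(=O)N1CCOC1=O
F6 | step 4 | (3E,4S,5R)-4-(tert-butyldimethylsilyloxy)-3-(3,3-dimethoxypropylidene)-5-(2-methylprop-1-en-1-yl)oxolan-2-one | COC(OC)C/C=C1/C(=O)O[C@H](C=C(C)C)[C@H]1O[Si](C)(C)C(C)(C)C
F7 | step 4 | 3-[(3E,4S,5R)-4-(tert-butyldimethylsilyloxy)-5-(2-methylprop-1-en-1-yl)-2-oxooxolan-3-ylidene]propanal | O=CC/C=C1/C(=O)O[C@H](C=C(C)C)[C@H]1O[Si](C)(C)C(C)(C)C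
F8 | step 4 | (2Z,6E,8R)-10-[(3E,4S,5R)-4-(tert-butyldimethylsilyloxy)-5-(2-methylprop-1-en-1-yl)-2-oxooxolan-3-ylidene]-8-hydroxy-3,7-dimethyldeca-2,6-dien-1-yl benzoate | O[C@H](C/C=C1/C(=O)O[C@H](C=C(C)C)[C@H]1O[Si](C)(C)C(C)(C)C)/C(C)=C/CC/C(C)=C\COC(=O)c1ccccc1
F9 | step 12 | 1-iodo-2-methylprop-1-ene | CC(C)=CI
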